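Time is what we have to stretch: alpha was read up to 15.0 h, and the new flasks stand for 40 h.

| setting | alpha | grey | red | green | blue | teal |
|---|---|---|---|---|---|---|
| substrate | 0.11 M | 0.030 M | 0.060 M | 0.060 M | 0.10 M | 0.15 M |
| solid reagent | 1.8 equiv | 1.80 equiv | 1.20 equiv | 1.80 equiv | 1.80 equiv | 2.70 equiv |
| initiator | 2.7 mol% | 1.5 mol% | 8 mol% | 10 mol% | 2.7 mol% | 10 mol% |
| temperature | 70 °C | 70 °C | 70 °C | 50 °C | 70 °C | 70 °C |
| remark | run made earlier |  |  |  |  |  |
| time |  | 40 h | 40 h | 40 h | 40 h | 40 h |

alpha run (percent of the substrate charged)

| time / h | product / % | substrate / % |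
|---|---|---|
| 4.00 | 4.3 | 95.5 |
| 8.00 | 11.9 | 88.1 |
| 10.0 | 16.1 | 83.4 |
| 15.0 | 26.2 | 73.7 |

(readings scatter by 0.3 percentage points)

- solid reagent is a solid; its amount is given per volume of the solution
- the earlier runs were read with a standard deviation of 0.3 percentage points
- at the start none of the solid reagent is in solution
- the earlier runs do not show what temperature does; that part of a forecast is a guess
- no earlier run changes the charge of initiator; that part of a forecast is a guess

- all flasks from highest to lowest amount of product, in percent of the substrate charged, at 40 h (grey / red / green / blue / teal)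
- the amount of product, in percent of the substrate charged of the flask you put first, at 40 h
- the amount of product, in percent of the substrate charged of the flask you put last, at 40 h

We work with the fraction left. Between 8.00 h and 15.0 h alpha falls from 88.1% to 73.7% of its charge, so the loss rate, the share of the remaining substrate that goes each hour 0.0255 h⁻¹, stands as a reading; held constant, it is a pseudo-first-order constant.

We bracket blue, which has alpha's equivalents, loading and temperature at 0.10 M instead of 0.11 M. The other flasks change initiator or temperature, which alpha does not test.

From below: if the rate follows [substrate], the loss rate holds, so 39.0% is left at 40 h and product reaches 61.0%.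

From above: alpha's straight line gives 0.00225 M h⁻¹, and that molar rate would take blue to 85.0%. But blue's charges are scaled down by 0.909; if the rate scales with them and does not rise above alpha's late line, blue stays on that line in percent, so we take 77.3% as the estimate for the top of the bracket.

The forecast orders teal > grey > red > blue > green, with teal at 92% (75% to 100%) and green at 25% (8% to 50%). For blue it says “it should reach about 70 %, allowing for some late slowing”, which lies inside our bracket.

The flasks give teal > red > blue > grey > green.

    substrate + second chain carrier → released group + first chain carrier (k = 2800 M⁻¹ s⁻¹, Ea = 38.0 kJ mol⁻¹)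
    2 first chain carrier → ended chains A (k = 7.80 × 10⁶ M⁻¹ s⁻¹, Ea = 11.0 kJ mol⁻¹)
    partner + first chain carrier → product + second chain carrier (k = 1100 M⁻¹ s⁻¹, Ea = 43.0 kJ mol⁻¹)
    initiator → 2 initiating radical (k = 1.40 × 10⁻⁶ s⁻¹, Ea = 122 kJ mol⁻¹)
    2 second chain carrier → ended chains B (k = 3.00 × 10⁸ M⁻¹ s⁻¹, Ea = 15.0 kJ mol⁻¹)
    solid reagent ⇌ partner, rate k6*(cs6 - [partner]) while solid is left; crystals form when [partner] > cs6 (solubility = 0.0500 M, k = 5.30 × 10⁻⁵ s⁻¹)
    substrate + initiating radical → capped initiator + first chain carrier (k = 1.50 × 10⁵ M⁻¹ s⁻¹, Ea = 31.0 kJ mol⁻¹)
    (constants at 70 °C)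

Teal gives 87.1%, green 21.5%, and blue 64.8%, inside the bracket. Grey reaches 41.2%, and blue given grey's 1.5 mol% loading gives 53.4%. Blue's 35% left at 40.0 h makes its loss rate, averaged over the run, 0.0262 h⁻¹, against 0.0255 h⁻¹ read on alpha. Green's 78% left at 40.0 h gives 0.00607 h⁻¹; held to 400 h, that reckons a product of 91.2%, and green then stands at 94.1%.

The earlier runs and the new flask were computed for substances that don't exist; scatter was added.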